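**Alder's lag.** The alder run is our clock, so we read it first: D climbs 31 percentage points between 3.00 min and 6.00 min, and this steep stretch, drawn back to zero D, meets the time axis at 1.00 min. We call this reading the lag, the induction period of the curve.

| flask | E | Z | temperature | remark | time |
|---|---|---|---|---|---|
| alder | 0.20 M | 0.33 M | 110 °C | run made earlier |  |
| south-east | 0.20 M | 0.220 M |  | at 110 °C until 20 min, from then on at 70 °C | 40 min |
| east | 0.20 M | 0.220 M |  | at 70 °C throughout | 10 min |

alder run (percent of the E charged): time / min: D / % = 1.50: 6.2; 3.00: 20.8; 5.00: 41.7; 6.00: 52.0; 8.00: 63.7

(scatter of a reading: 1 percentage point)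

- the earlier runs do not show what temperature does; that part of a forecast is a guess

- which one finishes higher in amount of D, in percent of the E charged ("neither" within 2 percentage points) (south-east / east / neither)
- amount of D at the end, in percent of the E charged, south-east
- amount of D at the end, in percent of the E charged, east

**Hot minutes.** We turn each flask into alder minutes. A minute at 110 °C counts in full and a minute at 70 °C counts a tenth, which is our guess, and we scale both by the ratio of cZ to alder's, assuming first order in Z. East then has 0.667 min and south-east 14.7 min.

**East, two ways.** East's hot minutes stand short of the lag, so the straight line gives no D. A power law through the first two readings, with exponent 1.75, gives 1.50%. They part, so we look at the next pair of readings, whose exponent is lower, 1.36. On these readings the exponent falls with time, so we expect it steeper before the first reading, and then the power law reads high there. We commit to east well under that figure.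

**South-east's gap.** We reckon the small thing, the gap to full conversion. Alder's gap shrinks by a rate of 0.140 min⁻¹ over its last readings, which leaves 14.3% and so D near 85.7%. Of this our reckoning gives the cool stretch 2.9 points.

**The forecast.** It says south-east, with 83% for south-east, lower than ours, and 2% for east, higher than our power-law ceiling: “The induction period then leaves D near 1–2%.”

**The flasks.** South-east ends at 80.4%, lower than our figure, and east at 0.0892%, far under the power law, so south-east finishes higher.

    E ⇌ J (K = 6.20, k = 0.0113 s⁻¹, Ea = 111 kJ mol⁻¹, ΔH = −49.0 kJ mol⁻¹)
    Z → Q (k = 0.00789 s⁻¹, Ea = 98.0 kJ mol⁻¹)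
    J + Q → D (k = 0.0172 M⁻¹ s⁻¹, Ea = 67.0 kJ mol⁻¹)
    Z ⇌ L (K = 0.210, k = 0.00181 s⁻¹, Ea = 98.0 kJ mol⁻¹, ΔH = −48.0 kJ mol⁻¹)
    (constants at 110 °C)

**At 95 °C.** Take east at 95 °C, with its other settings held. Spreading our tenth evenly over the temperature span gives a slowdown of 2.37, so this flask has 2.81 min of hot time, and the lag is shorter than that. Alder's steep line then gives 18.8%. The flask gives D 17.8% after 10.0 min, with J at 59.4%.

All runs were generated by integration on assumed constants; noise was put on by code.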